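**Plan**

Numbering (daucane): C1 is the quaternary ring-fusion carbon (CH3), then C2, C3, C4 (carbinol carbon, i-Pr), C5 (ring-fusion CH), C6 (CH–O-acyl), C7, C8 (=C–CH3), C9 (=CH), C10. Ring A is the cyclopentane, ring B the cycloheptene. β is the face of the angular CH3, α the other face.
Enabling feature: in ring B the C8=C9 olefin lies 1,4 to the C5–C6 bond, and H-5 and O-6 are cis (both α), which is the imprint of a syn hydration of a C5=C6 olefin. Ring B is therefore a latent cyclohepta-1,4-diene, with C7 alone between the olefins and the C1–C10 bond opposite. That is the retron of a cis-divinylcyclopropane Cope rearrangement.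
Cuts, in retrosynthetic order: the C6–O acyl bond; C4–i-Pr (back to a C4 ketone); H-5/O-6 (hydroboration); the C8 methyl (back to CO2Me); then C7–C8 and C1–C10 together. This leaves a 2-vinylcyclopentenyl silyl ether and methyl 2-diazobut-3-enoate.
Forward: ring A is bought as a bromocyclopentenone and turned into the diene. Ring B is closed on it in one operation. Then follow C5/C6, the C8 methyl, the C4 carbinol and finally the aroyl group.
Stereochemistry: a temporary C4 carbinol (β-OSiEt3, from a CBS reduction) and the chiral rhodium catalyst together set quaternary C1. With the β face closed by CH3 and OSiEt3, borane adds from the α face and sets C5 and C6. C4 is then erased by oxidation and rebuilt by α-face isopropyl addition under the control of C1, C5 and C6.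

Key step: step 7

Assumption: the sense of induction of Rh2(S-DOSP)4, dirhodium tetrakis[(S)-N-(4-dodecylphenylsulfonyl)prolinate], is taken from its behaviour with monosubstituted olefins. If the diene responds in the opposite sense, the equally available mirror-image catalyst is used and nothing else changes.
Abbreviations: TES = triethylsilyl, TBS = tert-butyldimethylsilyl.

**Step 1**
Reactants: 1 2-bromo-3-methylcyclopent-2-en-1-one
Product: 2 (S)-2-bromo-3-methylcyclopent-2-en-1-ol
Conditions: (R)-2-methyl-CBS-oxazaborolidine (10 mol %), BH3·SMe2, THF, −20 °C; MeOH quench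
Reagents that add atoms: none
Why: Corey–Bakshi–Shibata reduction, in which the bromoalkene arm acts as the large and the ring CH2 as the small ketone substituent, so that the (R)-catalyst should deliver hydride to the face that gives the (S)-carbinol (future C4, oxygen β).

**Step 2**
Reactants: 2 (S)-2-bromo-3-methylcyclopent-2-en-1-ol
Product: 3 (S)-(2-bromo-3-methylcyclopent-2-en-1-yloxy)triethylsilane
Conditions: Et3SiCl, imidazole, CH2Cl2, 0 → 23 °C
Reagents that add atoms: chlorotriethylsilane, CC[Si](Cl)(CC)CC
Why: Standard silylation of a secondary allylic alcohol; the TES group is large enough to screen the β face in steps 7 and 8 and can later be removed beside a TBS ether.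

**Step 3**
Reactants: 3 (S)-(2-bromo-3-methylcyclopent-2-en-1-yloxy)triethylsilane
Product: 4 (S)-(2-ethenyl-3-methylcyclopent-2-en-1-yloxy)triethylsilane (diene C7=C6–C5=C1; OTES on C4)
Conditions: Bu3SnCH=CH2, Pd(PPh3)4 (5 mol %), toluene, 100 °C
Reagents that add atoms: tributyl(vinyl)stannane, C=C[Sn](CCCC)(CCCC)CCCC
Why: Stille coupling of an alkenyl bromide with a vinylstannane under zerovalent palladium, which leaves the allylic silyl ether and its stereocentre untouched.

**Step 4**
Reactants: 5 methyl acetoacetate
Product: 6 methyl 2-diazo-3-oxobutanoate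
Conditions: 4-acetamidobenzenesulfonyl azide, Et3N, MeCN, 0 → 23 °C
Reagents that add atoms: 4-acetamidobenzenesulfonyl azide, CC(=O)Nc1ccc(cc1)S(=O)(=O)N=[N+]=[N-]
Why: Regitz diazo transfer to an active methylene compound.

**Step 5**
Reactants: 6 methyl 2-diazo-3-oxobutanoate
Product: 7 methyl 2-diazo-3-hydroxybutanoate (racemic)
Conditions: NaBH4, MeOH, 0 °C
Reagents that add atoms: none
Why: Chemoselective borohydride reduction of the ketone of an α-diazo-β-keto ester, the diazo ester being inert; the new carbinol centre disappears in step 6.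

**Step 6**
Reactants: 7 methyl 2-diazo-3-hydroxybutanoate
Product: 8 methyl 2-diazobut-3-enoate
Conditions: POCl3, Et3N, CH2Cl2, 0 °C; taken up in hexanes and used at once
Reagents that add atoms: none
Why: Phosphorylation and β-elimination is the established dehydration of 3-hydroxy-2-diazo esters to vinyldiazoacetates; the product is used immediately because it slowly closes to a pyrazole.

**Step 7**
Reactants: 4 (S)-(2-ethenyl-3-methylcyclopent-2-en-1-yloxy)triethylsilane; 8 methyl 2-diazobut-3-enoate
Product: 10 hydroazulene dienoate (olefins C5=C6 and C8=C9; CO2Me on C8; CH3 β on C1; OTES β on C4), via cis-divinylcyclopropane 9 (not isolated)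
Conditions: Rh2(S-DOSP)4 (1 mol %), hexanes, 8 (1.5 equiv) added over 2 h at 0 °C, then 65 °C
Reagents that add atoms: none
Why: The catalyst expels N2 from 8 to give a donor/acceptor rhodium vinylcarbenoid, which cyclopropanates the terminal C6=C7 vinyl group of 4 in a concerted asynchronous addition that places the cyclopentenyl group cis to the carbenoid vinyl group (bonds C7–C8 and C6–C8, compound 9), and 9 then undergoes a [3,3]-sigmatropic Cope rearrangement through the obligatory boat transition state, in which the strained C6–C8 bond breaks and C10 bonds to C1. The closest known reaction type is the tandem cyclopropanation/Cope rearrangement of vinyldiazoacetates with 1,3-dienes, a formal (4+3) cycloaddition that is known to build quaternary carbons from fully substituted diene termini. The three-membered ring closes by (2+1) carbene addition and is only transient, whereas seven-membered ring B closes by sigmatropic ring expansion of that cyclopropane, so that both olefins come out cis and exactly at C5=C6 and C8=C9. The only lasting new stereocentre, quaternary C1, follows stereospecifically from the configuration of C6 and C8 in 9, which the chiral catalyst sets, because the boat geometry lets C10 reach only one face of C1; the OTES group on the β face of C4 favours the same α-face approach, so catalyst and substrate should be matched. The step needs site selectivity for the monosubstituted vinyl group over the tetrasubstituted ring olefin and over insertion into the allylic C4–H bond, which the steric demand of the carbenoid and the high rate of cyclopropanation of terminal olefins should secure, and the regiochemistry (CO2Me on C8) follows because the carbene carbon stays bonded to the former CH2 terminus C7. The ester that stabilises the carbenoid marks the carbon that becomes the C8 methyl group and meanwhile deactivates C8=C9 for step 8.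

**Step 8**
Reactants: 10 hydroazulene dienoate
Product: 12 6α-hydroxy ester (5α-H; trans-fused; 4β-OTES; CO2Me on C8), via C6-borane 11 (not isolated)
Conditions: BH3·THF, THF, 0 → 23 °C; then 30 % H2O2, aq NaOH, 0 °C
Reagents that add atoms: hydrogen peroxide, OO; borane–tetrahydrofuran, B.C1CCOC1 (boron only in 11)
Why: Brown hydroboration–oxidation adds H and B syn with boron on the less substituted C6, which is the cis H-5/O-6 pattern of the target; the β face of C5=C6 is flanked by the angular CH3 and the OTES group, so borane should enter from the α face, the acrylate-type C8=C9 olefin is too electron-poor to compete, and the C–B bond is oxidised with retention.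

**Step 9**
Reactants: 12 6α-hydroxy ester
Product: 13 6α-OTBS, 4β-OTES ester
Conditions: TBSOTf, 2,6-lutidine, CH2Cl2, 0 °C
Reagents that add atoms: tert-butyldimethylsilyl triflate, CC(C)(C)[Si](C)(C)OS(=O)(=O)C(F)(F)F
Why: Silylation of a hindered secondary alcohol with a silyl triflate; the TBS ether survives the hydride steps and the later TES removal and is a poor leaving group beside the ketone of 18.

**Step 10**
Reactants: 13 6α-OTBS, 4β-OTES ester
Product: 14 primary allylic alcohol (CH2OH on C8)
Conditions: i-Bu2AlH, CH2Cl2, −78 °C; aq potassium sodium tartrate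
Reagents that add atoms: none
Why: 1,2-Reduction of an α,β-unsaturated ester to the allylic alcohol with diisobutylaluminium hydride, to which both silyl ethers are inert.

**Step 11**
Reactants: 14 primary allylic alcohol
Product: 16 8-methyl bis-silyl ether (4β-OTES; 6α-OTBS; C8=C9), via allylic mesylate 15 (not isolated)
Conditions: MsCl, Et3N, THF, −20 °C; then LiEt3BH (excess), −20 → 0 °C
Reagents that add atoms: methanesulfonyl chloride, CS(=O)(=O)Cl (only in 15)
Why: Deoxygenation of a primary allylic alcohol by mesylation and SN2 displacement with triethylborohydride at the unhindered CH2 terminus, so that the olefin stays at C8=C9 and the activating ester has become the natural methyl group.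

**Step 12**
Reactants: 16 8-methyl bis-silyl ether
Product: 18 C4 ketone (5α-H; 6α-OTBS), via C4-alcohol 17 (not isolated)
Conditions: IBX (3 equiv), DMSO, 23 °C
Reagents that add atoms: none
Why: IBX in DMSO is known to cleave TES ethers without touching TBS ethers and then to oxidise the freed secondary alcohol in the same flask, and the weakly acidic medium should spare the epimerisable C5–H and the β-silyloxy group.

**Step 13**
Reactants: 18 C4 ketone
Product: 19 6-O-TBS-jaeschkeanadiol (4β-OH; 4α-i-Pr)
Conditions: i-PrMgCl, CeCl3 (dried), THF, −78 → 0 °C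
Reagents that add atoms: isopropylmagnesium chloride, CC(C)[Mg]Cl
Why: 1,2-Addition of a weakly basic organocerium reagent to an enolisable hindered ketone; the β face of the cyclopentanone is closed by the angular CH3 and by C6 with its OTBS group while the α face shows only H-5, so the nucleophile should enter from α.

**Step 14**
Reactants: 19 6-O-TBS-jaeschkeanadiol
Product: 20 jaeschkeanadiol
Conditions: Bu4NF, THF, 23 → 45 °C
Reagents that add atoms: none
Why: Fluoride-mediated cleavage of a secondary TBS ether, with no base-sensitive group left in the molecule.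

**Step 15**
Reactants: 21 4-hydroxybenzoic acid
Product: 23 4-(tert-butyldimethylsilyloxy)benzoic acid, via silyl ester 22 (not isolated)
Conditions: TBSCl (2.2 equiv), imidazole, DMF, 23 °C; then AcOH/THF/H2O, 23 °C
Reagents that add atoms: tert-butyldimethylsilyl chloride, CC(C)(C)[Si](C)(C)Cl
Why: Exhaustive silylation followed by selective hydrolysis of the much more labile silyl ester, a standard phenol protection of hydroxy acids.

**Step 16**
Reactants: 20 jaeschkeanadiol; 23 4-(tert-butyldimethylsilyloxy)benzoic acid
Product: 24 O-TBS-ferutinine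
Conditions: DCC, DMAP (cat.), CH2Cl2, 23 °C
Reagents that add atoms: none
Why: Steglich esterification, in which only the equatorial secondary C6–OH reacts because the tertiary C4–OH next to the isopropyl group is too hindered.

**Step 17**
Reactants: 24 O-TBS-ferutinine
Product: 25 ferutinine
Conditions: Bu4NF, AcOH, THF, 0 °C
Reagents that add atoms: none
Why: Buffered fluoride cleaves the aryl silyl ether rapidly, while the hindered benzoate, the tertiary alcohol and the olefin are left alone.

**Compound list**

1 | 2-bromo-3-methylcyclopent-2-en-1-one | CC1=C(Br)C(=O)CC1 | starting material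
2 | (S)-2-bromo-3-methylcyclopent-2-en-1-ol | CC1=C(Br)[C@@H](O)CC1 | intermediate
3 | (S)-(2-bromo-3-methylcyclopent-2-en-1-yloxy)triethylsilane | CC1=C(Br)[C@@H](O[Si](CC)(CC)CC)CC1 | intermediate
4 | (S)-(2-ethenyl-3-methylcyclopent-2-en-1-yloxy)triethylsilane | CC1=C(C=C)[C@@H](O[Si](CC)(CC)CC)CC1 | intermediate
5 | methyl acetoacetate | CC(=O)CC(=O)OC | starting material
6 | methyl 2-diazo-3-oxobutanoate | CC(=O)C(=[N+]=[N-])C(=O)OC | intermediate
7 | methyl 2-diazo-3-hydroxybutanoate (racemic) | CC(O)C(=[N+]=[N-])C(=O)OC | intermediate
8 | methyl 2-diazobut-3-enoate | C=CC(=[N+]=[N-])C(=O)OC | intermediate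
9 | methyl (1S,2S)-1-ethenyl-2-[(5S)-2-methyl-5-(triethylsilyloxy)cyclopent-1-en-1-yl]cyclopropane-1-carboxylate (vinyl and cyclopentenyl cis) | COC(=O)[C@]1(C=C)C[C@H]1C2=C(C)CC[C@@H]2O[Si](CC)(CC)CC | intermediate
10 | methyl (3S,8aR)-8a-methyl-3-(triethylsilyloxy)-1,2,3,5,8,8a-hexahydroazulene-6-carboxylate (hydroazulene dienoate) | COC(=O)C1=CC[C@@]2(C)CC[C@H](O[Si](CC)(CC)CC)C2=CC1 | intermediate
11 | C6 α-borane of 10 (5α-H, 6α-BH2) | COC(=O)C1=CC[C@@]2(C)CC[C@H](O[Si](CC)(CC)CC)[C@@H]2[C@@H](B)C1 | intermediate
12 | 6α-hydroxy ester (1β-CH3, 4β-OTES, 5α-H, CO2Me on C8, C8=C9) | COC(=O)C1=CC[C@@]2(C)CC[C@H](O[Si](CC)(CC)CC)[C@@H]2[C@@H](O)C1 | intermediate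
13 | 6α-OTBS, 4β-OTES ester | COC(=O)C1=CC[C@@]2(C)CC[C@H](O[Si](CC)(CC)CC)[C@@H]2[C@@H](O[Si](C)(C)C(C)(C)C)C1 | intermediate
14 | primary allylic alcohol (CH2OH on C8) | OCC1=CC[C@@]2(C)CC[C@H](O[Si](CC)(CC)CC)[C@@H]2[C@@H](O[Si](C)(C)C(C)(C)C)C1 | intermediate
15 | allylic mesylate of 14 | CS(=O)(=O)OCC1=CC[C@@]2(C)CC[C@H](O[Si](CC)(CC)CC)[C@@H]2[C@@H](O[Si](C)(C)C(C)(C)C)C1 | intermediate
16 | 8-methyl bis-silyl ether (4β-OTES, 6α-OTBS) | CC1=CC[C@@]2(C)CC[C@H](O[Si](CC)(CC)CC)[C@@H]2[C@@H](O[Si](C)(C)C(C)(C)C)C1 | intermediate
17 | 4β-alcohol (6α-OTBS) | CC1=CC[C@@]2(C)CC[C@H](O)[C@@H]2[C@@H](O[Si](C)(C)C(C)(C)C)C1 | intermediate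
18 | C4 ketone (5α-H, 6α-OTBS, trans-fused) | CC1=CC[C@@]2(C)CCC(=O)[C@@H]2[C@@H](O[Si](C)(C)C(C)(C)C)C1 | intermediate
19 | 6-O-TBS-jaeschkeanadiol (4β-OH, 4α-i-Pr) | CC1=CC[C@@]2(C)CC[C@@](O)(C(C)C)[C@@H]2[C@@H](O[Si](C)(C)C(C)(C)C)C1 | intermediate
20 | jaeschkeanadiol, (3R,3aS,4S,8aR)-6,8a-dimethyl-3-(propan-2-yl)-1,2,3,3a,4,5,8,8a-octahydroazulene-3,4-diol | CC1=CC[C@@]2(C)CC[C@@](O)(C(C)C)[C@@H]2[C@@H](O)C1 | intermediate
21 | 4-hydroxybenzoic acid | OC(=O)c1ccc(O)cc1 | starting material
22 | tert-butyldimethylsilyl 4-(tert-butyldimethylsilyloxy)benzoate | CC(C)(C)[Si](C)(C)OC(=O)c1ccc(O[Si](C)(C)C(C)(C)C)cc1 | intermediate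
23 | 4-(tert-butyldimethylsilyloxy)benzoic acid | OC(=O)c1ccc(O[Si](C)(C)C(C)(C)C)cc1 | intermediate
24 | O-TBS-ferutinine | CC1=CC[C@@]2(C)CC[C@@](O)(C(C)C)[C@@H]2[C@@H](OC(=O)c2ccc(O[Si](C)(C)C(C)(C)C)cc2)C1 | intermediate
25 | ferutinine, (3R,3aS,4S,8aR)-3-hydroxy-6,8a-dimethyl-3-(propan-2-yl)-1,2,3,3a,4,5,8,8a-octahydroazulen-4-yl 4-hydroxybenzoate | CC1=CC[C@@]2(C)CC[C@@](O)(C(C)C)[C@@H]2[C@@H](OC(=O)c2ccc(O)cc2)C1 | target

**Step count and risks**

Total steps: 17. Longest linear sequence: 13 (steps 1–3, 7–14, 16 and 17).

Steps most likely to fail: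

Step 7.
- What may go wrong: the unsubstituted vinyldiazoacetate may be lost by electrocyclisation. The carbenoid may be attacked at its vinylogous carbon or may insert into the doubly activated C4–H bond. Facial selectivity may be poor if catalyst and substrate prove mismatched. The Cope step may be sluggish because the C1 methyl group points into the boat.
- Fallback (sets out from 6 and 4, comes back at 10): 6 is silylated with TBSOTf/Et3N to the bench-stable methyl 3-(tert-butyldimethylsilyloxy)-2-diazobut-3-enoate F1. Its less electrophilic carbenoid has no free vinylogous position. With Rh2(S-PTAD)4, dirhodium tetrakis[(S)-(1-adamantyl)(phthalimido)acetate] (enantiomer chosen as in the assumption), it is added to 4. This gives, through the siloxy-substituted cis-divinylcyclopropane F2, the C9-silyloxy dienoate F3. CsF and PhNTf2 turn the enol silane into the C9 enol triflate F4. Reduction with Pd(OAc)2/PPh3, HCO2H and Et3N in DMF removes the triflate and gives 10.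

Step 8.
- What may go wrong: the olefin, flanked by two substituted carbons, may react slowly. Reduction of the acrylate unit may compete. α-Face selectivity may be incomplete if ring B folds under the olefin.
- Fallback (sets out from 10, comes back at 12): m-CPBA/NaHCO3 epoxidises only the electron-rich C5=C6 olefin, from the same open α face, to the 5α,6α-epoxide F5. Cp2TiCl (trivalent titanium, made from Cp2TiCl2 and Mn) with 1,4-cyclohexadiene in THF opens the C5–O bond homolytically to the tertiary C5 radical. O-6 keeps its α configuration, and the hydrogen atom is delivered to C5 from the face not closed by CH3 and OTES. This gives 12 after work-up.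

Step 13.
- What may go wrong: enolisation may cause C5 epimerisation or β-elimination of the silyloxy group. β-Hydride transfer from the isopropyl reagent may reduce the ketone. The hindered ketone may convert poorly.
- Fallback (sets out from 18, comes back at 19): the smaller isopropenyl nucleophile cannot transfer a β-hydride. As CH2=C(CH3)MgBr with CeCl3 in THF at −78 °C, it is added from the same α face to give the 4α-isopropenyl carbinol F6. H2 with RhCl(PPh3)3 in benzene/EtOH then saturates only the 1,1-disubstituted olefin beside the trisubstituted C8=C9 and gives 19.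

**Further compounds**
F1 | step 7 | methyl 3-(tert-butyldimethylsilyloxy)-2-diazobut-3-enoate | C=C(O[Si](C)(C)C(C)(C)C)C(=[N+]=[N-])C(=O)OC
F2 | step 7 | siloxy-substituted cis-divinylcyclopropane | COC(=O)[C@]1(C(=C)O[Si](C)(C)C(C)(C)C)C[C@H]1C2=C(C)CC[C@@H]2O[Si](CC)(CC)CC
F3 | step 7 | C9-silyloxy dienoate | COC(=O)C1=C(O[Si](C)(C)C(C)(C)C)C[C@@]2(C)CC[C@H](O[Si](CC)(CC)CC)C2=CC1
F4 | step 7 | C9 enol triflate | COC(=O)C1=C(OS(=O)(=O)C(F)(F)F)C[C@@]2(C)CC[C@H](O[Si](CC)(CC)CC)C2=CC1
F5 | step 8 | 5α,6α-epoxide | COC(=O)C1=CC[C@@]2(C)CC[C@H](O[Si](CC)(CC)CC)[C@@]23O[C@H]3C1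
F6 | step 13 | 4α-isopropenyl carbinol | CC1=CC[C@@]2(C)CC[C@@](O)(C(C)=C)[C@@H]2[C@@H](O[Si](C)(C)C(C)(C)C)C1
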